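**Retrosynthetic overview**
1. Target ⇐ hydrogenolysis of three benzyl ethers and reduction of a cis-dihydrobenzofuran ester; the dihydrobenzofuran (last ring) ⇐ enantioselective dirhodium-carbenoid C–H insertion of an aryl diazoacetate into its ortho ArCH2O group.
2. Aryl diazoacetate ⇐ aryl iodide + ethyl diazoacetate (Pd); ArCH2O ether ⇐ silyl-protected iodophenol; 3-hydroxyoxolane ⇐ α-hydroxy-γ-lactone by lactol ionic hydrogenation (the lactone ring becomes the oxolane ring).
3. α-Hydroxy-α-benzyl lactone ⇐ enolate benzylation, then enolate hydroxylation, of a cis-4,5-disubstituted γ-butyrolactone (both anti to the ring substituents).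
4. Key C–C bond (lactone C4–C5 = oxolane C3–C2): the chiral-carbene homoenolate of (E)-4-(benzyloxy)but-2-enal adds through its β-carbon to the aldehyde of silylated 5-iodovanillin, joining two carbons that are both electrophilic in normal polarity, and lactonises cis.
5. Ring order: γ-lactone → oxolane (same ring, C=O to CH2) → dihydrobenzofuran.

Assumption: the target is taken exactly as the SMILES defines it (aryl cis to CH2OH in both the oxolane and the dihydrobenzofuran); both enantiomers of the triazolium salt are equally available, and one trial run settles the choice; for the dirhodium catalyst the enantiomer named is the one expected from the closest reported cases, and its equally available antipode is used if the sense proves opposite.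

**Route**

Step 1
Reactants: 1 4-(benzyloxy)-3-methoxybenzyl alcohol
Product: 2 4-(benzyloxy)-3-methoxybenzyl bromide
Conditions: PBr3 (0.4 equiv), Et2O, 0 °C
Reagents that add atoms: phosphorus tribromide, BrP(Br)Br
Why: Standard conversion of an electron-rich benzylic alcohol into its bromide (SN2 displacement on the phosphite ester); no stereocenter.

Step 2
Reactants: 3 5-iodovanillin
Product: 4 3-iodo-5-methoxy-4-[(triisopropylsilyl)oxy]benzaldehyde
Conditions: TIPSCl, imidazole, DMF, 25–40 °C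
Reagents that add atoms: triisopropylsilyl chloride, CC(C)[Si](Cl)(C(C)C)C(C)C
Why: Phenol silylation gives a fluoride-labile group that is inert to carbene catalysis, amide bases, hydride and BF3, and that is twisted out of conjugation by its two ortho substituents so the aldehyde stays electrophilic; no stereocenter.

Step 3
Reactants: 5 allyl benzyl ether; 6 (E)-crotonaldehyde
Product: 7 (E)-4-(benzyloxy)but-2-enal
Conditions: crotonaldehyde in fourfold excess, second-generation Hoveyda–Grubbs catalyst (2 mol %), CH2Cl2, 40 °C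
Reagents that add atoms: none
Why: Olefin cross-metathesis of a terminal olefin with crotonaldehyde (propene is lost) gives the E-enal under thermodynamic control.

Step 4
Reactants: 4 3-iodo-5-methoxy-4-[(triisopropylsilyl)oxy]benzaldehyde; 7 (E)-4-(benzyloxy)but-2-enal
Product: 8 (4R,5R)-4-[(benzyloxy)methyl]-5-{3-iodo-5-methoxy-4-[(triisopropylsilyl)oxy]phenyl}oxolan-2-one
Conditions: cis-2-mesityl-5a,10b-dihydro-4H,6H-indeno[2,1-b][1,2,4]triazolo[4,3-d][1,4]oxazin-2-ium chloride (10 mol %, of the appropriate hand to give the (4R,5R) lactone), DBU (10 mol %), THF, 4 Å sieves, 25 °C; the enal (2 equiv in all) added by syringe pump over 8 h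
Reagents that add atoms: none
Why: Proposed new method: the carbene adds to enal 7 to give the extended Breslow intermediate, a homoenolate whose β-carbon attacks the aldehyde carbon of 4, and the resulting alkoxide closes onto the acyl azolium to release catalyst and lactone, a pure addition in which every atom of one molecule of 4 and one molecule of 7 ends up in 8; the closest known reaction is the carbene-catalysed enal plus aryl aldehyde γ-butyrolactone annulation (homoenolate [3+2] annulation), which is cis-selective through a hydrogen-bonded like approach, and here the chiral aminoindanol triazolium is asked to choose the homoenolate face so that C4 and C5 form as (4R,5R); aldehyde 4 is about as electrophilic as 4-chlorobenzaldehyde, benzyloxide is too poor a leaving group for β-elimination, the minor trans lactone is removed by chromatography, and the ee is raised by recrystallisation (residual enantiomer becomes a separable diastereomer after step 10).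

Step 5
Reactants: 8 (4R,5R)-4-[(benzyloxy)methyl]-5-{3-iodo-5-methoxy-4-[(triisopropylsilyl)oxy]phenyl}oxolan-2-one; 2 4-(benzyloxy)-3-methoxybenzyl bromide
Product: 10 (3S,4R,5R)-3-[4-(benzyloxy)-3-methoxybenzyl]-4-[(benzyloxy)methyl]-5-{3-iodo-5-methoxy-4-[(triisopropylsilyl)oxy]phenyl}oxolan-2-one, via lithium enolate 9 (not isolated)
Conditions: LiN(SiMe3)2 (1.1 equiv), THF, −78 °C; then the bromide (1.3 equiv), DMPU, −78 → −30 °C
Reagents that add atoms: none
Why: Alkylation of the lithium lactone enolate (the classical lignan α-benzylation) occurs on the face opposite the cis C4 and C5 substituents, setting C3 as S with the benzyl group trans to CH2OBn.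

Step 6
Reactants: 10 (3S,4R,5R)-3-[4-(benzyloxy)-3-methoxybenzyl]-4-[(benzyloxy)methyl]-5-{3-iodo-5-methoxy-4-[(triisopropylsilyl)oxy]phenyl}oxolan-2-one
Product: 12 (3S,4R,5R)-3-[4-(benzyloxy)-3-methoxybenzyl]-4-[(benzyloxy)methyl]-3-hydroxy-5-{3-iodo-5-methoxy-4-[(triisopropylsilyl)oxy]phenyl}oxolan-2-one, via potassium enolate 11 (not isolated)
Conditions: KN(SiMe3)2 (1.3 equiv), THF, −78 °C; then 2-(phenylsulfonyl)-3-phenyloxaziridine (1.5 equiv), −78 °C; AcOH quench
Reagents that add atoms: (±)-trans-2-(phenylsulfonyl)-3-phenyloxaziridine (Davis reagent), O=S(=O)(c1ccccc1)N1OC1c1ccccc1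
Why: Davis enolate hydroxylation: the planar potassium enolate is again attacked anti to the cis C4/C5 substituents, so oxygen enters trans and the benzyl group is pushed cis, giving the (3S) tertiary alcohol with all three carbon substituents on one face.

Step 7
Reactants: 12 (3S,4R,5R)-3-[4-(benzyloxy)-3-methoxybenzyl]-4-[(benzyloxy)methyl]-3-hydroxy-5-{3-iodo-5-methoxy-4-[(triisopropylsilyl)oxy]phenyl}oxolan-2-one
Product: 14 (3S,4R,5R)-3-[4-(benzyloxy)-3-methoxybenzyl]-4-[(benzyloxy)methyl]-5-{3-iodo-5-methoxy-4-[(triisopropylsilyl)oxy]phenyl}oxolan-3-ol, via lactol 13 (not isolated)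
Conditions: iBu2AlH (2.5 equiv), CH2Cl2, −78 °C; then Et3SiH (6 equiv), BF3·OEt2 (5 equiv), −78 → −30 °C; aq. NaHCO3, potassium sodium tartrate
Reagents that add atoms: none
Why: Lactone-to-cyclic-ether reduction (Kraus-type ionic hydrogenation): iBu2AlH stops at the aluminium lactolate at −78 °C, BF3 ionises only the anomeric C–O bond to an oxocarbenium ion that Et3SiH reduces to CH2, no stereocenter is touched, and the weakly donating, twisted silyloxy-iodoaryl group keeps the benzylic C5–O bond from ionising.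

Step 8
Reactants: 14 (3S,4R,5R)-3-[4-(benzyloxy)-3-methoxybenzyl]-4-[(benzyloxy)methyl]-5-{3-iodo-5-methoxy-4-[(triisopropylsilyl)oxy]phenyl}oxolan-3-ol; 2 4-(benzyloxy)-3-methoxybenzyl bromide
Product: 15 (3S,4R,5R)-3-[4-(benzyloxy)-3-methoxybenzyl]-5-(4-{[4-(benzyloxy)-3-methoxybenzyl]oxy}-3-iodo-5-methoxyphenyl)-4-[(benzyloxy)methyl]oxolan-3-ol
Conditions: CsF (3 equiv), the bromide (1.5 equiv), DMF, 25 °C
Reagents that add atoms: none
Why: Fluoride desilylation with in situ Williamson O-alkylation of the phenoxide installs the acid-labile electron-rich benzyl aryl ether only after the last Lewis-acid step; the tertiary alcohol is not alkylated under CsF.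

Step 9
Reactants: 15 (3S,4R,5R)-3-[4-(benzyloxy)-3-methoxybenzyl]-5-(4-{[4-(benzyloxy)-3-methoxybenzyl]oxy}-3-iodo-5-methoxyphenyl)-4-[(benzyloxy)methyl]oxolan-3-ol; 16 ethyl diazoacetate
Product: 17 ethyl 2-(2-{[4-(benzyloxy)-3-methoxybenzyl]oxy}-5-{(2R,3R,4S)-4-[4-(benzyloxy)-3-methoxybenzyl]-3-[(benzyloxy)methyl]-4-hydroxyoxolan-2-yl}-3-methoxyphenyl)-2-diazoacetate
Conditions: ethyl diazoacetate (1.5 equiv), Pd(PPh3)4 (5–10 mol %), Ag2CO3 (0.5 equiv), Et3N (1.3 equiv), toluene, 25 °C
Reagents that add atoms: none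
Why: Pd-catalysed cross-coupling of an aryl iodide with ethyl diazoacetate (Wang coupling; oxidative addition to zerovalent palladium, diazo group retained) converts the iodide directly into the donor–acceptor aryl diazoacetate under mild base at room temperature.

Step 10
Reactants: 17 ethyl 2-(2-{[4-(benzyloxy)-3-methoxybenzyl]oxy}-5-{(2R,3R,4S)-4-[4-(benzyloxy)-3-methoxybenzyl]-3-[(benzyloxy)methyl]-4-hydroxyoxolan-2-yl}-3-methoxyphenyl)-2-diazoacetate
Product: 18 ethyl (2R,3S)-2-[4-(benzyloxy)-3-methoxyphenyl]-5-{(2R,3R,4S)-4-[4-(benzyloxy)-3-methoxybenzyl]-3-[(benzyloxy)methyl]-4-hydroxyoxolan-2-yl}-7-methoxy-2,3-dihydro-1-benzofuran-3-carboxylate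
Conditions: Rh2(S-PTTL)4 (dirhodium tetrakis[N-phthaloyl-(S)-tert-leucinate], 2 mol %), toluene (0.01 M), −60 °C
Reagents that add atoms: none
Why: Intramolecular 1,5-C–H insertion of the divalent-rhodium carbenoid into the doubly activated benzylic OCH2 group (Hashimoto cis-dihydrobenzofuran synthesis) closes the last ring, the chiral carboxylate catalyst setting both new centers as the cis (2R,3S) ester; at low temperature and high dilution this is much faster than intermolecular O–H insertion with the hindered tertiary alcohol.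

Step 11
Reactants: 18 ethyl (2R,3S)-2-[4-(benzyloxy)-3-methoxyphenyl]-5-{(2R,3R,4S)-4-[4-(benzyloxy)-3-methoxybenzyl]-3-[(benzyloxy)methyl]-4-hydroxyoxolan-2-yl}-7-methoxy-2,3-dihydro-1-benzofuran-3-carboxylate
Product: 19 (3S,4R,5R)-3-[4-(benzyloxy)-3-methoxybenzyl]-5-{(2R,3R)-2-[4-(benzyloxy)-3-methoxyphenyl]-3-(hydroxymethyl)-7-methoxy-2,3-dihydro-1-benzofuran-5-yl}-4-[(benzyloxy)methyl]oxolan-3-ol
Conditions: iBu2AlH (5 equiv), CH2Cl2, −78 → −40 °C; aq. potassium sodium tartrate
Reagents that add atoms: none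
Why: Non-basic hydride reduction of the ester to the primary alcohol at low temperature avoids enolisation, so the epimerisable cis C3 center of the dihydrobenzofuran is kept.

Step 12
Reactants: 19 (3S,4R,5R)-3-[4-(benzyloxy)-3-methoxybenzyl]-5-{(2R,3R)-2-[4-(benzyloxy)-3-methoxyphenyl]-3-(hydroxymethyl)-7-methoxy-2,3-dihydro-1-benzofuran-5-yl}-4-[(benzyloxy)methyl]oxolan-3-ol
Product: 20 (3S,4R,5R)-3-(4-hydroxy-3-methoxybenzyl)-5-[(2R,3R)-2-(4-hydroxy-3-methoxyphenyl)-3-(hydroxymethyl)-7-methoxy-2,3-dihydro-1-benzofuran-5-yl]-4-(hydroxymethyl)oxolan-3-ol (CNP0284796.1)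
Conditions: H2 (1 atm), 10% Pd/C, EtOAc–MeOH 4:1, 25 °C, stopped at full conversion
Reagents that add atoms: none
Why: Catalytic hydrogenolysis of the three unhindered benzyl ethers under neutral conditions is faster than cleavage of the hindered secondary cyclic benzylic C–O bonds of the oxolane and dihydrobenzofuran, which need acid or pressure, and it leaves all five stereocenters untouched.

**Compound list**

1 | 4-(benzyloxy)-3-methoxybenzyl alcohol | OCc1ccc(OCc2ccccc2)c(OC)c1 | starting material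
2 | 4-(benzyloxy)-3-methoxybenzyl bromide | BrCc1ccc(OCc2ccccc2)c(OC)c1 | intermediate
3 | 5-iodovanillin (4-hydroxy-3-iodo-5-methoxybenzaldehyde) | O=Cc1cc(I)c(O)c(OC)c1 | starting material
4 | 3-iodo-5-methoxy-4-[(triisopropylsilyl)oxy]benzaldehyde | O=Cc1cc(I)c(O[Si](C(C)C)(C(C)C)C(C)C)c(OC)c1 | intermediate
5 | allyl benzyl ether | C=CCOCc1ccccc1 | starting material
6 | (E)-crotonaldehyde | C/C=C/C=O | starting material
7 | (E)-4-(benzyloxy)but-2-enal | O=C/C=C/COCc1ccccc1 | intermediate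
8 | (4R,5R)-4-[(benzyloxy)methyl]-5-{3-iodo-5-methoxy-4-[(triisopropylsilyl)oxy]phenyl}oxolan-2-one (cis lactone) | O=C1C[C@H](COCc2ccccc2)[C@H](c2cc(I)c(O[Si](C(C)C)(C(C)C)C(C)C)c(OC)c2)O1 | intermediate
9 | lithium enolate of 8 | [Li+].[O-]C1=C[C@H](COCc2ccccc2)[C@H](c2cc(I)c(O[Si](C(C)C)(C(C)C)C(C)C)c(OC)c2)O1 | intermediate (not isolated)
10 | (3S,4R,5R)-3-[4-(benzyloxy)-3-methoxybenzyl]-4-[(benzyloxy)methyl]-5-{3-iodo-5-methoxy-4-[(triisopropylsilyl)oxy]phenyl}oxolan-2-one | O=C1[C@@H](Cc2ccc(OCc3ccccc3)c(OC)c2)[C@H](COCc2ccccc2)[C@H](c2cc(I)c(O[Si](C(C)C)(C(C)C)C(C)C)c(OC)c2)O1 | intermediate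
11 | potassium enolate of 10 | [K+].[O-]C1=C(Cc2ccc(OCc3ccccc3)c(OC)c2)[C@H](COCc2ccccc2)[C@H](c2cc(I)c(O[Si](C(C)C)(C(C)C)C(C)C)c(OC)c2)O1 | intermediate (not isolated)
12 | (3S,4R,5R)-3-[4-(benzyloxy)-3-methoxybenzyl]-4-[(benzyloxy)methyl]-3-hydroxy-5-{3-iodo-5-methoxy-4-[(triisopropylsilyl)oxy]phenyl}oxolan-2-one | O=C1[C@](O)(Cc2ccc(OCc3ccccc3)c(OC)c2)[C@H](COCc2ccccc2)[C@H](c2cc(I)c(O[Si](C(C)C)(C(C)C)C(C)C)c(OC)c2)O1 | intermediate
13 | (3S,4R,5R)-3-[4-(benzyloxy)-3-methoxybenzyl]-4-[(benzyloxy)methyl]-5-{3-iodo-5-methoxy-4-[(triisopropylsilyl)oxy]phenyl}oxolane-2,3-diol (lactol, C2 epimers, present as its aluminium alkoxide) | OC1[C@](O)(Cc2ccc(OCc3ccccc3)c(OC)c2)[C@H](COCc2ccccc2)[C@H](c2cc(I)c(O[Si](C(C)C)(C(C)C)C(C)C)c(OC)c2)O1 | intermediate (not isolated)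
14 | (3S,4R,5R)-3-[4-(benzyloxy)-3-methoxybenzyl]-4-[(benzyloxy)methyl]-5-{3-iodo-5-methoxy-4-[(triisopropylsilyl)oxy]phenyl}oxolan-3-ol | C1[C@](O)(Cc2ccc(OCc3ccccc3)c(OC)c2)[C@H](COCc2ccccc2)[C@H](c2cc(I)c(O[Si](C(C)C)(C(C)C)C(C)C)c(OC)c2)O1 | intermediate
15 | (3S,4R,5R)-3-[4-(benzyloxy)-3-methoxybenzyl]-5-(4-{[4-(benzyloxy)-3-methoxybenzyl]oxy}-3-iodo-5-methoxyphenyl)-4-[(benzyloxy)methyl]oxolan-3-ol | C1[C@](O)(Cc2ccc(OCc3ccccc3)c(OC)c2)[C@H](COCc2ccccc2)[C@H](c2cc(I)c(OCc3ccc(OCc4ccccc4)c(OC)c3)c(OC)c2)O1 | intermediate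
16 | ethyl diazoacetate | CCOC(=O)C=[N+]=[N-] | starting material
17 | ethyl 2-(2-{[4-(benzyloxy)-3-methoxybenzyl]oxy}-5-{(2R,3R,4S)-4-[4-(benzyloxy)-3-methoxybenzyl]-3-[(benzyloxy)methyl]-4-hydroxyoxolan-2-yl}-3-methoxyphenyl)-2-diazoacetate | C1[C@](O)(Cc2ccc(OCc3ccccc3)c(OC)c2)[C@H](COCc2ccccc2)[C@H](c2cc(C(=[N+]=[N-])C(=O)OCC)c(OCc3ccc(OCc4ccccc4)c(OC)c3)c(OC)c2)O1 | intermediate
18 | ethyl (2R,3S)-2-[4-(benzyloxy)-3-methoxyphenyl]-5-{(2R,3R,4S)-4-[4-(benzyloxy)-3-methoxybenzyl]-3-[(benzyloxy)methyl]-4-hydroxyoxolan-2-yl}-7-methoxy-2,3-dihydro-1-benzofuran-3-carboxylate (cis) | C1[C@](O)(Cc2ccc(OCc3ccccc3)c(OC)c2)[C@H](COCc2ccccc2)[C@H](c2cc(OC)c3c(c2)[C@H](C(=O)OCC)[C@H](c2ccc(OCc4ccccc4)c(OC)c2)O3)O1 | intermediate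
19 | (3S,4R,5R)-3-[4-(benzyloxy)-3-methoxybenzyl]-5-{(2R,3R)-2-[4-(benzyloxy)-3-methoxyphenyl]-3-(hydroxymethyl)-7-methoxy-2,3-dihydro-1-benzofuran-5-yl}-4-[(benzyloxy)methyl]oxolan-3-ol | C1[C@](O)(Cc2ccc(OCc3ccccc3)c(OC)c2)[C@H](COCc2ccccc2)[C@H](c2cc(OC)c3c(c2)[C@H](CO)[C@H](c2ccc(OCc4ccccc4)c(OC)c2)O3)O1 | intermediate
20 | (3S,4R,5R)-3-(4-hydroxy-3-methoxybenzyl)-5-[(2R,3R)-2-(4-hydroxy-3-methoxyphenyl)-3-(hydroxymethyl)-7-methoxy-2,3-dihydro-1-benzofuran-5-yl]-4-(hydroxymethyl)oxolan-3-ol | COc1cc(C[C@@]2(O)CO[C@@H](c3cc(OC)c4c(c3)[C@H](CO)[C@H](c3ccc(O)c(OC)c3)O4)[C@H]2CO)ccc1O | target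

**Totals and risks**

Total step count: 12. Longest linear sequence: 10 steps (3 → 4 → 8 → 10 → 12 → 14 → 15 → 17 → 18 → 19 → 20; steps 2, 4–12).

The three steps most likely to fail:

Step 4 (chiral-carbene homoenolate annulation; enantiocontrol with a simple aryl aldehyde and the γ-benzyloxy enal are unproven). The fallback sets out from 4 (with 7) and returns at 8. The annulation is run with the achiral carbene from 1,3-dimesitylimidazolium chloride and DBU in THF, the best-precedented catalyst for enal/aryl aldehyde lactonisation, to give the racemic cis-lactone F1. Absolute configuration then comes from a classical resolution instead of the catalyst: F1 is opened with (S)-1-phenylethylamine and AlMe3 in CH2Cl2, the diastereomeric γ-hydroxy amides are separated by crystallisation or chromatography, and the (3R,4R)-hydroxy amide F2 is relactonised with catalytic TsOH in toluene at 60 °C, which expels the amine and gives 8.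

Step 7 (one-flask lactone-to-ether reduction; sluggish ionisation next to the tertiary alkoxide, or ionisation of the benzylic C–O bond by excess BF3). The fallback sets out from 12 and returns at 14. iBu2AlH at −78 °C is followed in the same flask by pyridine, DMAP and Ac2O (reductive acetylation) to give the isolable anomeric acetate F3. F3 ionises with only catalytic TMSOTf at −78 °C in the presence of Et3SiH, so the oxocarbenium ion is generated from a far better leaving group and without excess Lewis acid.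

Step 9 (Pd coupling of ethyl diazoacetate at a hindered, ortho-alkoxy aryl iodide). The fallback sets out from 15 and returns at 17. The carbon–carbon bond and the diazo group are introduced separately: Negishi-type α-arylation of 15 with BrZnCH2CO2Et (Pd2(dba)3, XPhos, THF, 50 °C) gives the aryl acetate F4, and Regitz diazo transfer to F4 with 4-acetamidobenzenesulfonyl azide and DBU in MeCN gives 17.

**Further compounds**

F1 | step 4 | racemic cis-4-[(benzyloxy)methyl]-5-{3-iodo-5-methoxy-4-[(triisopropylsilyl)oxy]phenyl}oxolan-2-one (1:1 mixture of the 4R,5R and 4S,5S enantiomers) | O=C1C[C@H](COCc2ccccc2)[C@H](c2cc(I)c(O[Si](C(C)C)(C(C)C)C(C)C)c(OC)c2)O1.O=C1C[C@@H](COCc2ccccc2)[C@@H](c2cc(I)c(O[Si](C(C)C)(C(C)C)C(C)C)c(OC)c2)O1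
F2 | step 4 | (3R,4R)-3-[(benzyloxy)methyl]-4-hydroxy-4-{3-iodo-5-methoxy-4-[(triisopropylsilyl)oxy]phenyl}-N-[(1S)-1-phenylethyl]butanamide | C[C@H](NC(=O)C[C@H](COCc1ccccc1)[C@H](c1cc(I)c(O[Si](C(C)C)(C(C)C)C(C)C)c(OC)c1)O)c1ccccc1
F3 | step 7 | (3S,4R,5R)-3-[4-(benzyloxy)-3-methoxybenzyl]-4-[(benzyloxy)methyl]-3-hydroxy-5-{3-iodo-5-methoxy-4-[(triisopropylsilyl)oxy]phenyl}oxolan-2-yl acetate (anomers) | CC(=O)OC1[C@](O)(Cc2ccc(OCc3ccccc3)c(OC)c2)[C@H](COCc2ccccc2)[C@H](c2cc(I)c(O[Si](C(C)C)(C(C)C)C(C)C)c(OC)c2)O1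
F4 | step 9 | ethyl 2-(2-{[4-(benzyloxy)-3-methoxybenzyl]oxy}-5-{(2R,3R,4S)-4-[4-(benzyloxy)-3-methoxybenzyl]-3-[(benzyloxy)methyl]-4-hydroxyoxolan-2-yl}-3-methoxyphenyl)acetate | C1[C@](O)(Cc2ccc(OCc3ccccc3)c(OC)c2)[C@H](COCc2ccccc2)[C@H](c2cc(CC(=O)OCC)c(OCc3ccc(OCc4ccccc4)c(OC)c3)c(OC)c2)O1
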